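**Retrosynthetic overview**
- The tetronic acid ring is the only ring made (the furan is bought in). It is closed last by Dieckmann condensation of an (E)-2-(propanoyloxy)enoate, whose geometry becomes the 5E exocyclic alkene.
- Key disconnection: the C(sp3)–C(sp3) bond between the diene-bearing methyl stereocentre (C6') and C5'. A racemic pentadienyl chloride (fragment 1) and a functionalised alkylzinc (fragment 2) are joined by an enantioconvergent nickel-catalysed radical Negishi coupling that sets C6'.
- Fragment 1: 3-bromofuran and 1-bromo-3-chloropropane (reductive coupling), propyne (syn-carbocupration fixes the Z trisubstituted alkene), crotonaldehyde, then chlorination.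
- Fragment 2: the same nickel-catalysed coupling on racemic 4-chloropent-2-ene sets C2'. Ozonolysis and a Still–Gennari-type olefination with an acyloxyphosphonate then install the enol ester.

Assumption: the absolute sense of the nickel/pybox couplings is assigned by analogy with known 1,3-dialkylallyl chloride couplings; if the (S,S)-ligand gives the S centres, the (R,R)-ligand is used in steps 6 and 12.

**Route**

Step 1
Reactants: 1 3-bromofuran; 2 1-bromo-3-chloropropane
Product: 3 3-(3-chloropropyl)furan
Conditions: NiI2 hydrate (10 mol %), 4,4'-di-tert-butyl-2,2'-bipyridine (10 mol %), NaI (25 mol %), pyridine (10 mol %), Zn dust (2 equiv), DMPU, 60 °C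
Reagents that add atoms: none
Why: Nickel-catalysed reductive cross-electrophile coupling of an aryl bromide with a primary alkyl bromide, in which the 3-furylnickel species captures the 3-chloropropyl radical and reductive elimination forms the C(sp2)–C(sp3) bond while the C–Cl bond is too slow to react; no stereocentre is made.

Step 2
Reactants: 3 3-(3-chloropropyl)furan; 4 propyne
Product: 8 3-[(4Z)-5-iodo-4-methylpent-4-en-1-yl]furan, via Grignard reagent 5 (not isolated), via alkylcopper 6 (not isolated), via alkenylcopper 7 (not isolated)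
Conditions: Mg, Et2O, reflux; CuBr·SMe2, Et2O/Me2S, −45 °C; 4, −25 °C; I2, THF, −50 → 0 °C
Reagents that add atoms: iodine, II
Why: Normant syn-carbocupration of propyne followed by iodinolysis with retention puts the alkyl chain on the internal carbon and cis to copper (then iodine), which fixes the Z trisubstituted alkene.

Step 3
Reactants: 8 3-[(4Z)-5-iodo-4-methylpent-4-en-1-yl]furan; 9 (2E)-but-2-enal
Product: 11 (2E,5Z)-9-(furan-3-yl)-6-methylnona-2,5-dien-4-ol (racemic), via alkenyllithium 10 (not isolated)
Conditions: t-BuLi (2 equiv), Et2O, −78 °C; 9, −78 °C; H2O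
Reagents that add atoms: none
Why: Iodine–lithium exchange with retention of alkene geometry and 1,2-addition of the alkenyllithium to the enal; the carbinol centre is left racemic because it is erased in step 12.

Step 4
Reactants: 11 (2E,5Z)-9-(furan-3-yl)-6-methylnona-2,5-dien-4-ol
Product: 13 3-[(4Z,6E)-8-chloro-4-methylnona-4,6-dien-1-yl]furan (racemic; main allylic isomer), via mesylate 12 (not isolated)
Conditions: MsCl, 2,4,6-collidine, LiCl, DMF, −20 → 0 °C; cold pentane extraction, used crude at once
Reagents that add atoms: lithium chloride, [Li+].[Cl-]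
Why: Mesylation and chloride displacement with allylic transposition into conjugation gives the secondary dienyl chloride as the main isomer; the racemic centre and any allylic isomers converge on one radical in step 12.

Step 5
Reactants: 14 (3E)-pent-3-en-2-ol (racemic)
Product: 15 (2E)-4-chloropent-2-ene (racemic)
Conditions: conc. aq. HCl, 0 °C → rt
Reagents that add atoms: hydrogen chloride, Cl
Why: SN1 substitution through the symmetrical 1,3-dimethylallyl cation, so allylic transposition returns the same racemic chloride.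

Step 6
Reactants: 15 (2E)-4-chloropent-2-ene; 16 (3-bromopropoxy)(tert-butyl)dimethylsilane
Product: 18 tert-butyl(dimethyl){[(4R,5E)-4-methylhept-5-en-1-yl]oxy}silane, via alkylzinc bromide 17 (not isolated)
Conditions: 16, Zn dust, I2 (5 mol %), DMA, 70 °C; then 15, NiCl2·glyme (5 mol %), (S,S)-2,6-bis[4-(2-phenylethyl)-4,5-dihydrooxazol-2-yl]pyridine (5.5 mol %), NaCl (4 equiv), DMA/DMF, −10 °C
Reagents that add atoms: none
Why: Nickel/pybox-catalysed enantioconvergent Negishi coupling of a racemic secondary allylic chloride, in which chloride abstraction by low-valent nickel gives the same symmetrical allyl radical from both enantiomers and C–C bond formation in the chiral nickel complex sets the new methyl-bearing centre as R by catalyst control.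

Step 7
Reactants: 18 tert-butyl(dimethyl){[(4R,5E)-4-methylhept-5-en-1-yl]oxy}silane
Product: 19 (2E,4R)-7-bromo-4-methylhept-2-ene
Conditions: Ph3PBr2, CH2Cl2, 0 °C → rt
Reagents that add atoms: dibromotriphenylphosphorane, BrP(Br)(c1ccccc1)(c1ccccc1)c1ccccc1
Why: Direct Appel-type conversion of a primary silyl ether into the bromide (oxyphosphonium formation, then SN2 by bromide at the primary carbon), which leaves the alkene and the allylic stereocentre untouched.

Step 8
Reactants: 19 (2E,4R)-7-bromo-4-methylhept-2-ene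
Product: 21 (2R)-5-bromo-2-methylpentanal, via ozonide 20 (not isolated)
Conditions: O3, CH2Cl2, −78 °C; PPh3, −78 °C → rt
Reagents that add atoms: ozone, [O-][O+]=O
Why: Ozonolysis with reductive work-up (Criegee mechanism) cleaves the propenyl group to the aldehyde under cold neutral conditions that do not epimerise the alpha stereocentre; the aldehyde is used at once.

Step 9
Reactants: 22 ethyl 2-oxoacetate
Product: 23 ethyl 2-[bis(2,2,2-trifluoroethoxy)phosphoryl]-2-hydroxyacetate
Conditions: (CF3CH2O)2P(O)H, toluene, 60 °C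
Reagents that add atoms: bis(2,2,2-trifluoroethyl) phosphite, O=[PH](OCC(F)(F)F)OCC(F)(F)F
Why: Pudovik addition of the P–H bond across the very electrophilic glyoxylate aldehyde, run without base to avoid the phospha-Brook rearrangement.

Step 10
Reactants: 23 ethyl 2-[bis(2,2,2-trifluoroethoxy)phosphoryl]-2-hydroxyacetate; 24 propanoyl chloride
Product: 25 ethyl 2-[bis(2,2,2-trifluoroethoxy)phosphoryl]-2-(propanoyloxy)acetate
Conditions: 24, pyridine, CH2Cl2, 0 °C
Reagents that add atoms: none
Why: O-acylation of the alpha-hydroxy phosphonate with an acid chloride under weakly basic conditions, which is faster than rearrangement of the hydroxy phosphonate.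

Step 11
Reactants: 21 (2R)-5-bromo-2-methylpentanal; 25 ethyl 2-[bis(2,2,2-trifluoroethoxy)phosphoryl]-2-(propanoyloxy)acetate
Product: 27 ethyl (2E,4R)-7-bromo-4-methyl-2-(propanoyloxy)hept-2-enoate, via potassium phosphonate anion 26 (not isolated)
Conditions: 25, KN(SiMe3)2, 18-crown-6, THF, −78 °C; then 21, −78 °C
Reagents that add atoms: none
Why: Proposed new method: Still–Gennari-type Horner–Wadsworth–Emmons olefination with an alpha-acyloxy phosphonoacetate; the trifluoroethyl phosphonate makes addition irreversible and elimination fast, so, as with the known alpha-methyl Still–Gennari reagents and the known olefinations of alpha-acyloxy dialkyl phosphonoacetates, the aldehyde residue should end up cis to the ester (the 2E enol ester), and the preformed non-basic anion does not epimerise C4.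

Step 12
Reactants: 27 ethyl (2E,4R)-7-bromo-4-methyl-2-(propanoyloxy)hept-2-enoate; 13 3-[(4Z,6E)-8-chloro-4-methylnona-4,6-dien-1-yl]furan
Product: 29 ethyl (2E,4R,8R,9E,11Z)-15-(furan-3-yl)-4,8,12-trimethyl-2-(propanoyloxy)pentadeca-2,9,11-trienoate, via alkylzinc bromide 28 (not isolated)
Conditions: 27, Zn dust, I2 (5 mol %), DMA, 70 °C; then 13, NiCl2·glyme (10 mol %), ligand of step 6 (11 mol %), NaCl (4 equiv), DMA/DMF, −10 °C
Reagents that add atoms: none
Why: Proposed new method: enantioconvergent nickel/pybox Negishi coupling extended from allylic to pentadienylic chlorides (closest known reaction: the coupling of racemic secondary allylic chlorides with alkylzinc halides used in step 6); chloride abstraction from either enantiomer and any allylic isomer of 13 gives one pentadienyl radical, which the chiral alkylnickel complex captures and couples at the methyl-bearing terminus (least hindered, keeps the diene conjugated, the tertiary terminus cannot couple), setting C8 as R by catalyst control with a 9E alkene and the 11Z alkene carried through.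

Step 13
Reactants: 29 ethyl (2E,4R,8R,9E,11Z)-15-(furan-3-yl)-4,8,12-trimethyl-2-(propanoyloxy)pentadeca-2,9,11-trienoate
Product: 30 (5E)-5-[(2R,6R,7E,9Z)-13-(furan-3-yl)-2,6,10-trimethyltrideca-7,9-dien-1-ylidene]-4-hydroxy-3-methylfuran-2(5H)-one
Conditions: LiN(SiMe3)2 (2.2 equiv), THF, −78 → 0 °C; then 1 M HCl
Reagents that add atoms: none
Why: Dieckmann condensation in which the propanoate enolate attacks the neighbouring ethyl ester in a 5-exo-trig closure driven by formation of the tetronate anion; the enol-ester double bond is not involved, so its geometry becomes the 5E exocyclic alkene and both stereocentres are untouched.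

**Compound list**
1 | 3-bromofuran | Brc1ccoc1 | starting material
2 | 1-bromo-3-chloropropane | ClCCCBr | starting material
3 | 3-(3-chloropropyl)furan | ClCCCc1ccoc1 | intermediate
4 | propyne | CC#C | starting material
5 | [3-(furan-3-yl)propyl]magnesium chloride | Cl[Mg]CCCc1ccoc1 | intermediate
6 | [3-(furan-3-yl)propyl]copper (MgBrCl complex) | [Cu]CCCc1ccoc1 | intermediate
7 | [(1Z)-5-(furan-3-yl)-2-methylpent-1-en-1-yl]copper | [Cu]/C=C(/C)CCCc1ccoc1 | intermediate
8 | 3-[(4Z)-5-iodo-4-methylpent-4-en-1-yl]furan | I/C=C(/C)CCCc1ccoc1 | intermediate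
9 | (2E)-but-2-enal | C/C=C/C=O | starting material
10 | [(1Z)-5-(furan-3-yl)-2-methylpent-1-en-1-yl]lithium | [Li]/C=C(/C)CCCc1ccoc1 | intermediate
11 | (2E,5Z)-9-(furan-3-yl)-6-methylnona-2,5-dien-4-ol (racemic) | C/C=C/C(O)/C=C(/C)CCCc1ccoc1 | intermediate
12 | (2E,5Z)-9-(furan-3-yl)-6-methylnona-2,5-dien-4-yl methanesulfonate (racemic) | C/C=C/C(OS(C)(=O)=O)/C=C(/C)CCCc1ccoc1 | intermediate
13 | 3-[(4Z,6E)-8-chloro-4-methylnona-4,6-dien-1-yl]furan (racemic) | CC(Cl)/C=C/C=C(/C)CCCc1ccoc1 | intermediate
14 | (3E)-pent-3-en-2-ol (racemic) | C/C=C/C(C)O | starting material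
15 | (2E)-4-chloropent-2-ene (racemic) | C/C=C/C(C)Cl | intermediate
16 | (3-bromopropoxy)(tert-butyl)dimethylsilane | BrCCCO[Si](C)(C)C(C)(C)C | starting material
17 | {3-[(tert-butyldimethylsilyl)oxy]propyl}zinc bromide | Br[Zn]CCCO[Si](C)(C)C(C)(C)C | intermediate
18 | tert-butyl(dimethyl){[(4R,5E)-4-methylhept-5-en-1-yl]oxy}silane | C/C=C/[C@H](C)CCCO[Si](C)(C)C(C)(C)C | intermediate
19 | (2E,4R)-7-bromo-4-methylhept-2-ene | C/C=C/[C@H](C)CCCBr | intermediate
20 | 3-[(2R)-5-bromopentan-2-yl]-5-methyl-1,2,4-trioxolane | CC1OOC(O1)[C@H](C)CCCBr | intermediate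
21 | (2R)-5-bromo-2-methylpentanal | O=C[C@H](C)CCCBr | intermediate
22 | ethyl 2-oxoacetate (ethyl glyoxylate) | CCOC(=O)C=O | starting material
23 | ethyl 2-[bis(2,2,2-trifluoroethoxy)phosphoryl]-2-hydroxyacetate (racemic) | CCOC(=O)C(O)P(=O)(OCC(F)(F)F)OCC(F)(F)F | intermediate
24 | propanoyl chloride | CCC(=O)Cl | starting material
25 | ethyl 2-[bis(2,2,2-trifluoroethoxy)phosphoryl]-2-(propanoyloxy)acetate (racemic) | CCOC(=O)C(OC(=O)CC)P(=O)(OCC(F)(F)F)OCC(F)(F)F | intermediate
26 | potassium salt of the carbanion of 25 | [K+].CCOC(=O)[C-](OC(=O)CC)P(=O)(OCC(F)(F)F)OCC(F)(F)F | intermediate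
27 | ethyl (2E,4R)-7-bromo-4-methyl-2-(propanoyloxy)hept-2-enoate | CCOC(=O)/C(OC(=O)CC)=C\[C@H](C)CCCBr | intermediate
28 | [(4R,5E)-7-ethoxy-4-methyl-7-oxo-6-(propanoyloxy)hept-5-en-1-yl]zinc bromide | CCOC(=O)/C(OC(=O)CC)=C\[C@H](C)CCC[Zn]Br | intermediate
29 | ethyl (2E,4R,8R,9E,11Z)-15-(furan-3-yl)-4,8,12-trimethyl-2-(propanoyloxy)pentadeca-2,9,11-trienoate | CCOC(=O)/C(OC(=O)CC)=C\[C@H](C)CCC[C@@H](C)/C=C/C=C(/C)CCCc1ccoc1 | intermediate
30 | (5E)-5-[(2R,6R,7E,9Z)-13-(furan-3-yl)-2,6,10-trimethyltrideca-7,9-dien-1-ylidene]-4-hydroxy-3-methylfuran-2(5H)-one | CC1=C(O)/C(=C\[C@H](C)CCC[C@@H](C)/C=C/C=C(/C)CCCc2ccoc2)OC1=O | target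

**Step count**
Total: 13 steps. Longest linear sequence: 7 steps (5, 6, 7, 8, 11, 12, 13).

**Steps most likely to fail, with fallbacks**

Step 12 (together with the labile chloride 13 that feeds it). The pentadienyl unit may couple at the wrong position, lose the 11Z geometry through the delocalised radical or nickel complex, or eliminate to a triene, and the enantioselectivity is untested on a dienyl chloride. The fallback sets out from 28 and 15 and comes back at 29; it keeps the radical coupling for the stereocentre but builds the diene from two geometrically defined halves. Alkylzinc 28 is coupled under the conditions of step 6 with the simple chloride 15 to give ethyl (2E,4R,8R,9E)-4,8-dimethyl-2-(propanoyloxy)undeca-2,9-dienoate F1. Ozone (CH2Cl2, −78 °C, Sudan red end point) attacks only the electron-rich 9,10-alkene and gives ethyl (2E,4R,8R)-4-methyl-8-(5-methyl-1,2,4-trioxolan-3-yl)-2-(propanoyloxy)non-2-enoate F2, which PPh3 reduces to ethyl (2E,4R,8R)-4,8-dimethyl-9-oxo-2-(propanoyloxy)non-2-enoate F3. Takai olefination (CrCl2, CHI3, THF/dioxane) gives ethyl (2E,4R,8R,9E)-10-iodo-4,8-dimethyl-2-(propanoyloxy)deca-2,9-dienoate F4. Negishi coupling (Pd(PPh3)4, THF, rt) with [(1Z)-5-(furan-3-yl)-2-methylpent-1-en-1-yl]zinc bromide F5, made from 8 by way of alkenyllithium 10 and ZnBr2, then gives 29.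

Step 11. The cis-to-ester selectivity of the acyloxy phosphonate is an extrapolation, and the thermodynamically preferred isomer is the wrong one. The fallback sets out from 21 and comes back at 27; it replaces stereoselective olefination by geometric editing. The olefination is run without regard to selectivity (for example 25 with LiCl and DBU in MeCN), and ethyl (2Z,4R)-7-bromo-4-methyl-2-(propanoyloxy)hept-2-enoate F6 is isolated. F6 is irradiated at 350 nm in MeCN with acetophenone as triplet sensitiser to a photostationary E/Z mixture; 27 is separated by chromatography and F6 is returned to the irradiation.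

Step 13. The propanoate enolate of an enol ester can fragment to methylketene, the base can deprotonate C4 (gamma to the ester), and the strained 5E alkene could drift to 5Z. The fallback sets out from 21 and comes back at 30; it builds the ring first and joins the chain to it. 4-Hydroxy-3-methylfuran-2(5H)-one F7 is O-methylated (Me2SO4, K2CO3, acetone) to 4-methoxy-3-methylfuran-2(5H)-one F8. Deprotonation at C5 (LiN(iPr)2, THF, −78 °C) gives lithium 4-methoxy-3-methylfuran-2-olate F9, which adds to 21 to give 5-[(2R)-5-bromo-1-hydroxy-2-methylpentyl]-4-methoxy-3-methylfuran-2(5H)-one F10. Mesylation (MsCl, Et3N) gives (2R)-5-bromo-1-(3-methoxy-4-methyl-5-oxo-2,5-dihydrofuran-2-yl)-2-methylpentyl methanesulfonate F11. DBU eliminates it to the ylidene tetronate, which is expected to be mainly 5Z; (5E)-5-[(2R)-5-bromo-2-methylpentylidene]-4-methoxy-3-methylfuran-2(5H)-one F12 is separated by chromatography. Zinc insertion (Zn dust, I2, DMA) gives [(4R,5E)-5-(3-methoxy-4-methyl-5-oxofuran-2(5H)-ylidene)-4-methylpentyl]zinc bromide F13. The coupling of step 12 with 13 gives (5E)-5-[(2R,6R,7E,9Z)-13-(furan-3-yl)-2,6,10-trimethyltrideca-7,9-dien-1-ylidene]-4-methoxy-3-methylfuran-2(5H)-one F14, and LiCl in DMF at 80 °C cleaves the methyl ether to 30.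

**Further compounds**
F1 | step 12 | ethyl (2E,4R,8R,9E)-4,8-dimethyl-2-(propanoyloxy)undeca-2,9-dienoate | CCOC(=O)/C(OC(=O)CC)=C\[C@H](C)CCC[C@@H](C)/C=C/C
F2 | step 12 | ethyl (2E,4R,8R)-4-methyl-8-(5-methyl-1,2,4-trioxolan-3-yl)-2-(propanoyloxy)non-2-enoate | CCOC(=O)/C(OC(=O)CC)=C\[C@H](C)CCC[C@@H](C)C1OOC(C)O1
F3 | step 12 | ethyl (2E,4R,8R)-4,8-dimethyl-9-oxo-2-(propanoyloxy)non-2-enoate | CCOC(=O)/C(OC(=O)CC)=C\[C@H](C)CCC[C@@H](C)C=O
F4 | step 12 | ethyl (2E,4R,8R,9E)-10-iodo-4,8-dimethyl-2-(propanoyloxy)deca-2,9-dienoate | CCOC(=O)/C(OC(=O)CC)=C\[C@H](C)CCC[C@@H](C)/C=C/I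
F5 | step 12 | [(1Z)-5-(furan-3-yl)-2-methylpent-1-en-1-yl]zinc bromide | Br[Zn]/C=C(/C)CCCc1ccoc1
F6 | step 11 | ethyl (2Z,4R)-7-bromo-4-methyl-2-(propanoyloxy)hept-2-enoate | CCOC(=O)/C(OC(=O)CC)=C/[C@H](C)CCCBr
F7 | step 13 | 4-hydroxy-3-methylfuran-2(5H)-one | CC1=C(O)COC1=O
F8 | step 13 | 4-methoxy-3-methylfuran-2(5H)-one | COC1=C(C)C(=O)OC1
F9 | step 13 | lithium 4-methoxy-3-methylfuran-2-olate | [Li+].[O-]c1occ(OC)c1C
F10 | step 13 | 5-[(2R)-5-bromo-1-hydroxy-2-methylpentyl]-4-methoxy-3-methylfuran-2(5H)-one | COC1=C(C)C(=O)OC1C(O)[C@H](C)CCCBr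
F11 | step 13 | (2R)-5-bromo-1-(3-methoxy-4-methyl-5-oxo-2,5-dihydrofuran-2-yl)-2-methylpentyl methanesulfonate | COC1=C(C)C(=O)OC1C(OS(C)(=O)=O)[C@H](C)CCCBr
F12 | step 13 | (5E)-5-[(2R)-5-bromo-2-methylpentylidene]-4-methoxy-3-methylfuran-2(5H)-one | CC1=C(OC)/C(=C\[C@H](C)CCCBr)OC1=O
F13 | step 13 | [(4R,5E)-5-(3-methoxy-4-methyl-5-oxofuran-2(5H)-ylidene)-4-methylpentyl]zinc bromide | CC1=C(OC)/C(=C\[C@H](C)CCC[Zn]Br)OC1=O
F14 | step 13 | (5E)-5-[(2R,6R,7E,9Z)-13-(furan-3-yl)-2,6,10-trimethyltrideca-7,9-dien-1-ylidene]-4-methoxy-3-methylfuran-2(5H)-one | CC1=C(OC)/C(=C\[C@H](C)CCC[C@@H](C)/C=C/C=C(/C)CCCc2ccoc2)OC1=O
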